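**Retrosynthetic overview**
1. The strategy rests on the pyran ring (O1–C2–C3=C4–C4a–C8a): its cis C3=C4 bond lies between the gem-dimethyl carbon C2 and C4a of benzene ring A, which maps onto a 1,1-dimethylallyl ether on the C8a oxygen and a vinyl group on C4a. Ring-closing metathesis forms C3=C4 as the last skeletal bond, and only fluoride deprotection follows.
2. The metathesis precursor is cut at the enol ether O–CH bond into the S benzylic alcohol 8 and the Z vinyl iodide 15. A copper-catalysed vinylation joins them with retention at both the carbinol and the alkene; an olefination of the matching unsymmetrical ketone would not fix the enol ether geometry.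
3. Alcohol 8 comes from 4'-hydroxy-2'-methoxyacetophenone by bromination at C5', Suzuki vinylation, O-(1,1-dimethylpropargyl)ation, Lindlar reduction and Corey–Bakshi–Shibata reduction.
4. Iodide 15 comes from SEM-protected 2-bromo-5-methylphenol by copper-catalysed anti-carbomagnesiation of propargyl alcohol, iodinolysis and TIPS protection.
5. Ring order: ring A and the cresol ring are bought; the pyran ring is the only ring made, in step 10.

Key step: step 10

Remark on the chemistry: from compound 7 onward all work-ups and chromatography are kept neutral or basic (Et3N-washed silica), because the tertiary allyl aryl ether, the electron-rich benzylic C–O bond and the enol ether ionise under acid. Locants O1 to C8a are those of 2H-chromene.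

**Route**

Step 1
Reactants: 1 4'-hydroxy-2'-methoxyacetophenone
Product: 2 5'-bromo-4'-hydroxy-2'-methoxyacetophenone
Conditions: NBS (1.02 equiv), MeCN, 0 °C to rt
Reagents that add atoms: N-bromosuccinimide, O=C1CCC(=O)N1Br
Why: Electrophilic aromatic bromination: C5' is ortho to the hydroxyl, para to the methoxyl and open, whereas C3' is squeezed between the two oxygen substituents and C6' is deactivated by the acetyl group, so bromine should enter at C5' and not at the acetyl methyl under these acid-free conditions.

Step 2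
Reactants: 2 5'-bromo-4'-hydroxy-2'-methoxyacetophenone; 3 potassium vinyltrifluoroborate
Product: 4 4'-hydroxy-2'-methoxy-5'-vinylacetophenone
Conditions: Pd(OAc)2 (3 mol%), SPhos (6 mol%), K2CO3 (3 equiv), 1,4-dioxane/H2O 5:1, 80 °C
Reagents that add atoms: none
Why: Suzuki–Miyaura coupling of an aryl bromide with a vinyltrifluoroborate; the electron-rich biarylphosphine lets zerovalent palladium insert into the electron-rich bromophenoxide, and neither the free phenol nor the ketone interferes.

Step 3
Reactants: 4 4'-hydroxy-2'-methoxy-5'-vinylacetophenone; 5 3-chloro-3-methylbut-1-yne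
Product: 6 2'-methoxy-4'-[(2-methylbut-3-yn-2-yl)oxy]-5'-vinylacetophenone
Conditions: DBU (1.3 equiv), CuCl2·2H2O (1 mol%), MeCN, 0 °C
Reagents that add atoms: none
Why: Copper-catalysed O-propargylation of a phenol by a tertiary propargylic chloride: the copper acetylide ionises to an allenylidene-type electrophile that the phenoxide captures at the tertiary carbon, the standard entry to aryl 1,1-dimethylpropargyl ethers, and 0 °C is far below the onset of propargyl Claisen rearrangement.

Step 4
Reactants: 6 2'-methoxy-4'-[(2-methylbut-3-yn-2-yl)oxy]-5'-vinylacetophenone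
Product: 7 2'-methoxy-4'-[(2-methylbut-3-en-2-yl)oxy]-5'-vinylacetophenone
Conditions: H2 (1 atm), Lindlar catalyst (Pd on CaCO3, poisoned with Pb(OAc)2), quinoline, EtOAc, rt, stopped after 1 equiv H2
Reagents that add atoms: none
Why: Lindlar semihydrogenation: the terminal alkyne binds to lead-poisoned palladium far more strongly than the styrene or the product alkene, so hydrogen uptake should stop at the 1,1-dimethylallyl ether with the vinyl group, the aryl ether and the ketone intact.

Step 5
Reactants: 7 2'-methoxy-4'-[(2-methylbut-3-en-2-yl)oxy]-5'-vinylacetophenone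
Product: 8 (1S)-1-{2-methoxy-4-[(2-methylbut-3-en-2-yl)oxy]-5-vinylphenyl}ethanol
Conditions: (R)-2-methyl-CBS-oxazaborolidine (15 mol%), catecholborane (1.8 equiv), toluene, −78 to −40 °C; MeOH quench, 1 M NaOH wash
Reagents that add atoms: none
Why: Corey–Bakshi–Shibata reduction: the ketone binds to the ring boron of the (R)-oxazaborolidine with the aryl group turned away from the catalyst and hydride is passed to its Re face, which gives the S alcohol; catecholborane is chosen because it does not hydroborate the two terminal alkenes at this temperature.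

Step 6
Reactants: 9 2-bromo-5-methylphenol
Product: 10 1-bromo-4-methyl-2-{[2-(trimethylsilyl)ethoxy]methoxy}benzene
Conditions: SEMCl (1.2 equiv), iPr2NEt (1.5 equiv), CH2Cl2, 0 °C to rt
Reagents that add atoms: 2-(trimethylsilyl)ethoxymethyl chloride, C[Si](C)(C)CCOCCl
Why: Williamson-type O-alkylation of a phenol with an α-chloro ether; the resulting acetal ether survives the Grignard chemistry that follows and falls to fluoride at the end.

Step 7
Reactants: 10 1-bromo-4-methyl-2-{[2-(trimethylsilyl)ethoxy]methoxy}benzene; 11 prop-2-yn-1-ol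
Product: 14 (Z)-3-iodo-2-(4-methyl-2-{[2-(trimethylsilyl)ethoxy]methoxy}phenyl)prop-2-en-1-ol, via arylmagnesium bromide 12 (not isolated), via alkenylmagnesium alkoxide 13 (not isolated)
Conditions: (a) 10 (2.4 equiv), Mg turnings, THF, 50 °C; (b) 11 (1.0 equiv), CuI (15 mol%), THF/Et2O, −10 °C to rt, 16 h; (c) I2 (2.0 equiv), THF, −20 to 0 °C; aq. Na2S2O3/NH4Cl
Reagents that add atoms: iodine, II
Why: Copper-catalysed anti-carbomagnesiation of a propargylic alcohol: the magnesium alkoxide steers the aryl group to C2 and magnesium to C3 on the side of the CH2O group (five-membered oxamagnesacycle), and iodinolysis of the C–Mg bond with retention leaves iodine cis to CH2OH, that is the Z iodide.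

Step 8
Reactants: 14 (Z)-3-iodo-2-(4-methyl-2-{[2-(trimethylsilyl)ethoxy]methoxy}phenyl)prop-2-en-1-ol
Product: 15 {[(Z)-3-iodo-2-(4-methyl-2-{[2-(trimethylsilyl)ethoxy]methoxy}phenyl)prop-2-en-1-yl]oxy}tri(propan-2-yl)silane
Conditions: TIPSCl (1.3 equiv), imidazole (2.5 equiv), DMF, rt
Reagents that add atoms: chlorotriisopropylsilane, CC(C)[Si](Cl)(C(C)C)C(C)C
Why: Silylation of the primary allylic alcohol with a bulky silyl chloride under imidazole catalysis; the alkene geometry is not touched.

Step 9
Reactants: 8 (1S)-1-{2-methoxy-4-[(2-methylbut-3-en-2-yl)oxy]-5-vinylphenyl}ethanol; 15 {[(Z)-3-iodo-2-(4-methyl-2-{[2-(trimethylsilyl)ethoxy]methoxy}phenyl)prop-2-en-1-yl]oxy}tri(propan-2-yl)silane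
Product: 16 {[(Z)-3-{(1S)-1-[2-methoxy-4-(2-methylbut-3-en-2-yloxy)-5-vinylphenyl]ethoxy}-2-(4-methyl-2-{[2-(trimethylsilyl)ethoxy]methoxy}phenyl)prop-2-en-1-yl]oxy}tri(propan-2-yl)silane (the S,Z diene)
Conditions: 15 (1.4 equiv), CuI (15 mol%), 3,4,7,8-tetramethyl-1,10-phenanthroline (30 mol%), Cs2CO3 (2.0 equiv), toluene, 75–80 °C, Ar, dark
Reagents that add atoms: none
Why: Copper-catalysed Ullmann-type C–O coupling of a vinyl iodide with an alcohol: the monovalent copper alkoxide of 8 replaces iodide at the sp2 carbon with retention of the double-bond geometry, so iodine cis to CH2OTIPS becomes oxygen cis to CH2OTIPS (Z), and because the C–O bond of the carbinol is never broken the S centre is carried over unchanged.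

Step 10
Reactants: 16 the S,Z diene
Product: 17 {[(Z)-3-[(1S)-1-(7-methoxy-2,2-dimethyl-2H-chromen-6-yl)ethoxy]-2-(4-methyl-2-{[2-(trimethylsilyl)ethoxy]methoxy}phenyl)prop-2-en-1-yl]oxy}tri(propan-2-yl)silane
Conditions: second-generation Grubbs catalyst RuCl2(=CHPh)(H2IMes)(PCy3) (5 mol%), 1,4-benzoquinone (10 mol%), CH2Cl2 (0.005 M), 40 °C; DMSO quench
Reagents that add atoms: none
Why: Ring-closing olefin metathesis: the ruthenium benzylidene exchanges with the unhindered vinyl group on C4a, the new alkylidene adds to the terminal CH2 of the 1,1-dimethylallyl ether through a ruthenacyclobutane, and cycloreversion releases ethylene and leaves the C3=C4 bond. The closest known reaction type is the ring-closing metathesis of 2-vinylaryl allyl ethers to 2H-chromenes. The pyran ring closes in the six-membered mode by joining C3 to C4; the cis geometry is imposed by the ring and the gem-dimethyl group on C2 favours the folded conformer. No stereocentre is formed, and the S carbinol centre and the Z enol ether are spectators under these neutral conditions. The step needs the catalyst to choose the two monosubstituted alkenes over the trisubstituted enol ether: that alkene is β,β-disubstituted and sits meta and para to the two reacting groups, so it cannot close a ring with either and could only react by a slow intermolecular path to a Fischer carbene. The quaternary allylic carbon rules out double-bond migration in the allyl ether, and benzoquinone scavenges ruthenium hydrides that could otherwise isomerise the enol ether.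

Step 11
Reactants: 17 the TIPS and SEM ether of the target
Product: 18 2-[(Z)-3-hydroxy-1-{(1S)-1-(7-methoxy-2,2-dimethyl-2H-chromen-6-yl)ethoxy}prop-1-en-2-yl]-5-methylphenol (CNP0279099.1)
Conditions: Bu4NF (1 M in THF, 6 equiv), THF, rt then 55 °C; pH 7 phosphate buffer; Et3N-washed silica
Reagents that add atoms: none
Why: Fluoride attacks silicon: the TIPS ether gives the alkoxide directly and the SEM group fragments to fluorotrimethylsilane, ethylene and formaldehyde to free the phenoxide, while the basic medium spares the acid-labile enol ether, the benzylic ether with its S centre and the chromene.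

**Compound list**
1 | 4'-hydroxy-2'-methoxyacetophenone | CC(=O)c1ccc(O)cc1OC | starting material
2 | 5'-bromo-4'-hydroxy-2'-methoxyacetophenone | CC(=O)c1cc(Br)c(O)cc1OC | intermediate
3 | potassium vinyltrifluoroborate | [K+].C=C[B-](F)(F)F | starting material
4 | 4'-hydroxy-2'-methoxy-5'-vinylacetophenone | CC(=O)c1cc(C=C)c(O)cc1OC | intermediate
5 | 3-chloro-3-methylbut-1-yne | CC(C)(Cl)C#C | starting material
6 | 2'-methoxy-4'-[(2-methylbut-3-yn-2-yl)oxy]-5'-vinylacetophenone | CC(=O)c1cc(C=C)c(OC(C)(C)C#C)cc1OC | intermediate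
7 | 2'-methoxy-4'-[(2-methylbut-3-en-2-yl)oxy]-5'-vinylacetophenone | CC(=O)c1cc(C=C)c(OC(C)(C)C=C)cc1OC | intermediate
8 | (1S)-1-{2-methoxy-4-[(2-methylbut-3-en-2-yl)oxy]-5-vinylphenyl}ethanol | COc1cc(OC(C)(C)C=C)c(C=C)cc1[C@H](C)O | intermediate
9 | 2-bromo-5-methylphenol | Cc1ccc(Br)c(O)c1 | starting material
10 | 1-bromo-4-methyl-2-{[2-(trimethylsilyl)ethoxy]methoxy}benzene | Cc1ccc(Br)c(OCOCC[Si](C)(C)C)c1 | intermediate
11 | prop-2-yn-1-ol | OCC#C | starting material
12 | (4-methyl-2-{[2-(trimethylsilyl)ethoxy]methoxy}phenyl)magnesium bromide | Cc1ccc([Mg]Br)c(OCOCC[Si](C)(C)C)c1 | intermediate (not isolated)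
13 | bromomagnesium (Z)-3-(bromomagnesio)-2-(4-methyl-2-{[2-(trimethylsilyl)ethoxy]methoxy}phenyl)prop-2-en-1-olate | Br[Mg]/C=C(\CO[Mg]Br)c1ccc(C)cc1OCOCC[Si](C)(C)C | intermediate (not isolated)
14 | (Z)-3-iodo-2-(4-methyl-2-{[2-(trimethylsilyl)ethoxy]methoxy}phenyl)prop-2-en-1-ol | I/C=C(\CO)c1ccc(C)cc1OCOCC[Si](C)(C)C | intermediate
15 | {[(Z)-3-iodo-2-(4-methyl-2-{[2-(trimethylsilyl)ethoxy]methoxy}phenyl)prop-2-en-1-yl]oxy}tri(propan-2-yl)silane | I/C=C(\CO[Si](C(C)C)(C(C)C)C(C)C)c1ccc(C)cc1OCOCC[Si](C)(C)C | intermediate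
16 | S,Z diene (metathesis precursor) | COc1cc(OC(C)(C)C=C)c(C=C)cc1[C@H](C)O/C=C(\CO[Si](C(C)C)(C(C)C)C(C)C)c1ccc(C)cc1OCOCC[Si](C)(C)C | intermediate
17 | TIPS and SEM ether of the target (metathesis product) | COc1cc2OC(C)(C)C=Cc2cc1[C@H](C)O/C=C(\CO[Si](C(C)C)(C(C)C)C(C)C)c1ccc(C)cc1OCOCC[Si](C)(C)C | intermediate
18 | 2-[(Z)-3-hydroxy-1-{(1S)-1-(7-methoxy-2,2-dimethyl-2H-chromen-6-yl)ethoxy}prop-1-en-2-yl]-5-methylphenol | COc1cc2c(cc1[C@H](C)O/C=C(\CO)c1ccc(C)cc1O)C=CC(C)(C)O2 | target

**Totals**
Total step count: 11. Longest linear sequence: 8 steps (steps 1–5, 9, 10, 11).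

**Steps most likely to fail**

Step 9. The hindered secondary alkoxide may transfer to copper so slowly that thermal [3,3] rearrangement of the 1,1-dimethylallyl aryl ether or reduction of the vinyl iodide outruns C–O bond formation. The fallback sets out from alcohol 8 and bromide 10 and comes back to the route at diene 16, building the enol ether by a Horner–Wittig olefination. Alcohol 8 is deprotonated (NaH, THF/DMF) and alkylated with (diphenylphosphoryl)methyl 4-methylbenzenesulfonate to give the (1S)-alkoxymethyl diphenylphosphine oxide F1. Commercial 2-hydroxy-N-methoxy-N-methylacetamide is silylated (TIPSCl, imidazole) to N-methoxy-N-methyl-2-[(triisopropylsilyl)oxy]acetamide F2. Bromide 10 is lithiated (n-BuLi, THF, −78 °C) and acylated with F2 to give the α-silyloxy ketone F3. Lithiated F1 (LDA, THF, −78 °C) adds to F3 to give β-hydroxy phosphine oxides. The two adducts with like configuration at the new centres, the (1R,2R) adduct F4 and the (1S,2S) adduct F5, are separated from the unlike pair by chromatography. Syn elimination with KH in THF should convert both into 16. Here the geometry is sorted by separation and not by the reaction, which is why this is the fallback.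

Step 10. The ruthenium carbene may be captured by the enol ether as a Fischer carbene (catalyst death, loss of the side chain), or ruthenium hydrides may scramble the Z geometry. The fallback sets out from ketone 7 and comes back at compound 17, closing the ring before the enol ether exists. Ketone 7 is cyclised with the second-generation Grubbs catalyst to 1-(7-methoxy-2,2-dimethyl-2H-chromen-6-yl)ethanone F6. Reduction as in step 5 gives (1S)-1-(7-methoxy-2,2-dimethyl-2H-chromen-6-yl)ethanol F7. Copper-catalysed vinylation of F7 with iodide 15 as in step 9 then gives 17; the chromene also removes the risk of Claisen rearrangement in that coupling.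

Step 11. The aryl SEM ether may collapse slowly, so that long exposure to hot basic fluoride degrades the product. The fallback sets out from iodide 14 and comes back at target 18, exchanging the phenol protecting group at a robust stage. Acidic methanolysis of 14 (HCl, MeOH, 45 °C) gives 2-[(Z)-3-hydroxy-1-iodoprop-1-en-2-yl]-5-methylphenol F8. Double silylation (TIPSCl, imidazole, DMF) gives the bis(triisopropylsilyl) ether F9. Coupling with 8 as in step 9 gives the bis-TIPS diene F10, and metathesis as in step 10 gives the bis-TIPS chromene F11. Both silyl ethers should then fall to Bu4NF/AcOH in THF at 0 °C to give 18.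

**Further compounds**
F1 | step 9 | ({(1S)-1-[2-methoxy-4-(2-methylbut-3-en-2-yloxy)-5-vinylphenyl]ethoxy}methyl)diphenylphosphine oxide | COc1cc(OC(C)(C)C=C)c(C=C)cc1[C@H](C)OCP(=O)(c1ccccc1)c1ccccc1
F2 | step 9 | N-methoxy-N-methyl-2-[(triisopropylsilyl)oxy]acetamide | CON(C)C(=O)CO[Si](C(C)C)(C(C)C)C(C)C
F3 | step 9 | 1-(4-methyl-2-{[2-(trimethylsilyl)ethoxy]methoxy}phenyl)-2-[(triisopropylsilyl)oxy]ethan-1-one | O=C(CO[Si](C(C)C)(C(C)C)C(C)C)c1ccc(C)cc1OCOCC[Si](C)(C)C
F4 | step 9 | (1R,2R)-1-(diphenylphosphoryl)-1-{(1S)-1-[2-methoxy-4-(2-methylbut-3-en-2-yloxy)-5-vinylphenyl]ethoxy}-2-(4-methyl-2-{[2-(trimethylsilyl)ethoxy]methoxy}phenyl)-3-[(triisopropylsilyl)oxy]propan-2-ol | COc1cc(OC(C)(C)C=C)c(C=C)cc1[C@H](C)O[C@@H]([C@](O)(CO[Si](C(C)C)(C(C)C)C(C)C)c1ccc(C)cc1OCOCC[Si](C)(C)C)P(=O)(c1ccccc1)c1ccccc1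
F5 | step 9 | (1S,2S) diastereomer of F4 | COc1cc(OC(C)(C)C=C)c(C=C)cc1[C@H](C)O[C@H]([C@@](O)(CO[Si](C(C)C)(C(C)C)C(C)C)c1ccc(C)cc1OCOCC[Si](C)(C)C)P(=O)(c1ccccc1)c1ccccc1
F6 | step 10 | 1-(7-methoxy-2,2-dimethyl-2H-chromen-6-yl)ethanone | CC(=O)c1cc2C=CC(C)(C)Oc2cc1OC
F7 | step 10 | (1S)-1-(7-methoxy-2,2-dimethyl-2H-chromen-6-yl)ethanol | COc1cc2OC(C)(C)C=Cc2cc1[C@H](C)O
F8 | step 11 | 2-[(Z)-3-hydroxy-1-iodoprop-1-en-2-yl]-5-methylphenol | I/C=C(\CO)c1ccc(C)cc1O
F9 | step 11 | bis(triisopropylsilyl) ether of F8 | I/C=C(\CO[Si](C(C)C)(C(C)C)C(C)C)c1ccc(C)cc1O[Si](C(C)C)(C(C)C)C(C)C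
F10 | step 11 | bis-TIPS S,Z diene | COc1cc(OC(C)(C)C=C)c(C=C)cc1[C@H](C)O/C=C(\CO[Si](C(C)C)(C(C)C)C(C)C)c1ccc(C)cc1O[Si](C(C)C)(C(C)C)C(C)C
F11 | step 11 | bis-TIPS ether of the target | COc1cc2OC(C)(C)C=Cc2cc1[C@H](C)O/C=C(\CO[Si](C(C)C)(C(C)C)C(C)C)c1ccc(C)cc1O[Si](C(C)C)(C(C)C)C(C)C
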